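**Retrosynthetic overview**
- The hydroquinone is unveiled last (oxidative demethylation, then reduction) after acetylation of C5′‑OH; the γ‑hydroxy enone comes from an N‑methylanilide plus a C5 alkenyllithium (C12′–C13′).
- Key disconnection C10′–C11′: nickel‑hydride‑catalysed enantioconvergent radical hydroalkylation of the terminal olefin of a C1′–C10′ triene alcohol with racemic 2‑bromopropanamide; this sets 11′S.
- C5′–C6′: asymmetric Ni/Cr coupling of a β,γ‑unsaturated aldehyde with an E‑dienyl iodide; this sets 5′S.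
- Both E‑trisubstituted olefins come from Zr‑catalysed methylalumination of but‑3‑yn‑1‑ol and pent‑1‑en‑4‑yne; aryl–C1′ comes from a Cu‑catalysed Grignard allylation.
- No ring is constructed: the benzene ring is carried from o‑cresol (ortho‑bromination, Teuber oxidation, reductive methylation).

Convention: side‑chain carbons are numbered C1′ (benzylic CH2) to C15′ (tertiary carbinol carbon); the target is then the 2′E,5′S,6′E,11′S,13′E isomer.

**Step 1**
Reactants: 1 2-methylphenol (o-cresol)
Product: 2 2-bromo-6-methylphenol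
Conditions: NBS (1.0 equiv), i‑Pr2NH (10 mol %), CH2Cl2, 0 °C → rt
Reagents that add atoms: N-bromosuccinimide BrN1C(=O)CCC1=O
Why: Amine‑mediated electrophilic ortho‑bromination of a phenol, in which the hydrogen‑bonded N‑bromoamine delivers bromine to the only free ortho position instead of para.

**Step 2**
Reactants: 2 2-bromo-6-methylphenol
Product: 3 2-bromo-6-methylcyclohexa-2,5-diene-1,4-dione
Conditions: (KSO3)2NO (2.5 equiv), KH2PO4, H2O/acetone, rt
Reagents that add atoms: potassium nitrosodisulfonate (KSO3)2NO [K+].[K+].[O]N(S(=O)(=O)[O-])S(=O)(=O)[O-]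
Why: Teuber oxidation, in which the nitroxyl radical salt converts a phenol with a free para position selectively into the para‑quinone under buffered aqueous conditions.

**Step 3**
Reactants: 3 2-bromo-6-methylcyclohexa-2,5-diene-1,4-dione
Product: 5 1-bromo-2,5-dimethoxy-3-methylbenzene, via bromohydroquinone 4 (not isolated)
Conditions: Na2S2O4, THF/H2O, rt; then KOH, Me2SO4, n‑Bu4NBr (cat.), 0 °C → rt, N2
Reagents that add atoms: dimethyl sulfate COS(=O)(=O)OC
Why: Reductive methylation, in which dithionite reduces the quinone and the air‑sensitive hydroquinone is O‑methylated in the same flask by a phase‑transfer Williamson etherification.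

**Step 4**
Reactants: 6 but-3-yn-1-ol; 7 formaldehyde (as paraformaldehyde)
Product: 10 (2E)-3-methylpent-2-ene-1,5-diol, via alkenylalane 8 (not isolated), via lithium alanate 9 (not isolated)
Conditions: Me3Al (3.0 equiv), Cp2ZrCl2 (25 mol %), CH2Cl2, 0 °C → rt; then n‑BuLi (1.0 equiv), THF/hexane, −78 °C; (CH2O)n, −78 °C → rt; aq. Rochelle salt
Reagents that add atoms: trimethylaluminium C[Al](C)C
Why: Negishi zirconium‑catalysed methylalumination is a syn addition that puts aluminium on the terminal alkyne carbon, so hydroxymethylation of the derived alanate with retention gives only the E trisubstituted olefin.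

**Step 5**
Reactants: 10 (2E)-3-methylpent-2-ene-1,5-diol
Product: 11 (3E)-5-chloro-3-methylpent-3-en-1-ol
Conditions: NCS (1.1 equiv), Me2S (1.2 equiv), CH2Cl2, −20 → 0 °C
Reagents that add atoms: N-chlorosuccinimide ClN1C(=O)CCC1=O
Why: Corey–Kim chlorination, in which only the allylic alkoxysulfonium ion is displaced by chloride (SN2, no allylic shift) at 0 °C, so the saturated primary alcohol and the olefin geometry are untouched.

**Step 6**
Reactants: 5 1-bromo-2,5-dimethoxy-3-methylbenzene; 11 (3E)-5-chloro-3-methylpent-3-en-1-ol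
Product: 13 (3E)-5-(2,5-dimethoxy-3-methylphenyl)-3-methylpent-3-en-1-ol, via aryl Grignard reagent 12 (not isolated)
Conditions: 5 (2.2 equiv), Mg, THF, 45 °C; then CuI (10 mol %), 11 (1.0 equiv), THF, −20 °C → rt
Reagents that add atoms: none
Why: Copper‑catalysed Grignard allylic substitution, in which the aryl group attacks the unhindered CH2Cl terminus (SN2) because the γ carbon is fully substituted, with retention of E geometry, the first equivalent of Grignard serving only to deprotonate the hydroxyl.

**Step 7**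
Reactants: 13 (3E)-5-(2,5-dimethoxy-3-methylphenyl)-3-methylpent-3-en-1-ol
Product: 14 (3E)-5-(2,5-dimethoxy-3-methylphenyl)-3-methylpent-3-enal
Conditions: Dess–Martin periodinane (1.3 equiv), pyridine, CH2Cl2, 0 °C; used at once
Reagents that add atoms: none
Why: Dess–Martin oxidation under pyridine buffering gives the β,γ‑unsaturated aldehyde without migration of the double bond into conjugation.

**Step 8**
Reactants: 15 pent-1-en-4-yne
Product: 17 (1E)-1-iodo-2-methylpenta-1,4-diene, via dienylalane 16 (not isolated)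
Conditions: Me3Al (2.0 equiv), Cp2ZrCl2 (20 mol %), CH2Cl2, 0 °C → rt; then I2, THF, −30 → 0 °C
Reagents that add atoms: trimethylaluminium C[Al](C)C; iodine II
Why: Negishi carboalumination (the alkyne reacts far faster than the monosubstituted alkene) followed by iodinolysis of the C–Al bond with retention gives the E alkenyl iodide.

**Step 9**
Reactants: 14 (3E)-5-(2,5-dimethoxy-3-methylphenyl)-3-methylpent-3-enal; 17 (1E)-1-iodo-2-methylpenta-1,4-diene
Product: 18 (2E,5S,6E)-1-(2,5-dimethoxy-3-methylphenyl)-3,7-dimethyldeca-2,6,9-trien-5-ol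
Conditions: CrCl2 (3.0 equiv), chiral oxazoline–sulfonamide ligand (3.3 equiv, enantiomer giving 5S), Et3N (3.3 equiv), NiCl2 (5 mol %), THF, rt
Reagents that add atoms: none
Why: Asymmetric Nozaki–Hiyama–Kishi coupling, in which the nickel‑activated alkenyl iodide is transferred to ligand‑bound chromium and adds chemoselectively to the aldehyde with retention of olefin geometry, the chiral sulfonamide ligand on chromium selecting the aldehyde face that gives 5′S.

**Step 10**
Reactants: 19 2-bromopropanoyl bromide; 20 N-methylaniline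
Product: 21 rac-2-bromo-N-methyl-N-phenylpropanamide
Conditions: Et3N (1.1 equiv), CH2Cl2, 0 °C
Reagents that add atoms: none
Why: Schotten–Baumann‑type N‑acylation of a secondary aniline by an acyl bromide.

**Step 11 (key step)**
Reactants: 18 (2E,5S,6E)-1-(2,5-dimethoxy-3-methylphenyl)-3,7-dimethyldeca-2,6,9-trien-5-ol; 21 rac-2-bromo-N-methyl-N-phenylpropanamide
Product: 22 (2S,6E,8S,10E)-12-(2,5-dimethoxy-3-methylphenyl)-8-hydroxy-N,2,6,10-tetramethyl-N-phenyldodeca-6,10-dienamide
Conditions: NiBr2·glyme (10 mol %), chiral bis(oxazoline) ligand (12 mol %, enantiomer giving 2S), (EtO)3SiH (2.5 equiv), K3PO4·H2O (2.5 equiv), Et2O/DMF, 0 °C → rt; aq. NH4F work‑up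
Reagents that add atoms: none
Why: Nickel‑hydride‑catalysed enantioconvergent hydroalkylation (radical cross‑coupling), in which Ni–H adds anti‑Markovnikov to the only monosubstituted olefin, the bromoamide is converted to a planar α‑amido radical that is captured by the chiral alkylnickel, and reductive elimination forms C10′–C11′ with the ligand fixing 11′S from either enantiomer of the bromide.

**Step 12**
Reactants: 23 2-methylbut-3-yn-2-ol
Product: 24 (3E)-2-methyl-4-(tributylstannyl)but-3-en-2-ol
Conditions: Bu3SnH (1.1 equiv), PdCl2(PPh3)2 (1 mol %), THF, 0 °C → rt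
Reagents that add atoms: tributyltin hydride CCCC[SnH](CCCC)CCCC
Why: Palladium‑catalysed syn hydrostannation of a terminal alkyne, in which the bulky tertiary carbinol steers tin to the terminal carbon and gives the E alkenylstannane.

**Step 13**
Reactants: 22 (2S,6E,8S,10E)-12-(2,5-dimethoxy-3-methylphenyl)-8-hydroxy-N,2,6,10-tetramethyl-N-phenyldodeca-6,10-dienamide; 24 (3E)-2-methyl-4-(tributylstannyl)but-3-en-2-ol
Product: 26 (3E,6S,10E,12S,14E)-16-(2,5-dimethoxy-3-methylphenyl)-2,12-dihydroxy-2,6,10,14-tetramethylhexadeca-3,10,14-trien-5-one, via dilithio alkenyl reagent 25 (not isolated)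
Conditions: 24 (3.3 equiv), n‑BuLi (6.6 equiv), THF, −78 → −20 °C; then 22, −78 → −40 °C; inverse quench into cold aq. NaH2PO4
Reagents that add atoms: none
Why: Tin–lithium exchange gives the alkenyllithium with retention of E geometry, and its acyl substitution on the tertiary anilide stops at a tetrahedral adduct that releases the enone only on quench, so the α‑methyl stereocentre of the branched amide is not epimerised (one equivalent of reagent is consumed by the free hydroxyl).

**Step 14**
Reactants: 26 (3E,6S,10E,12S,14E)-16-(2,5-dimethoxy-3-methylphenyl)-2,12-dihydroxy-2,6,10,14-tetramethylhexadeca-3,10,14-trien-5-one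
Product: 27 (2E,5S,6E,11S,13E)-1-(2,5-dimethoxy-3-methylphenyl)-15-hydroxy-3,7,11,15-tetramethyl-12-oxohexadeca-2,6,13-trien-5-yl acetate
Conditions: Ac2O (3 equiv), pyridine, DMAP (2 mol %), CH2Cl2, 0 °C
Reagents that add atoms: acetic anhydride CC(=O)OC(C)=O
Why: Chemoselective O‑acetylation by nucleophilic catalysis, in which the secondary allylic alcohol is acylated with retention at C5′ while the tertiary alcohol is too hindered to react at 0 °C.

**Step 15**
Reactants: 27 (2E,5S,6E,11S,13E)-1-(2,5-dimethoxy-3-methylphenyl)-15-hydroxy-3,7,11,15-tetramethyl-12-oxohexadeca-2,6,13-trien-5-yl acetate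
Product: 29 (2E,5S,6E,11S,13E)-1-(2,5-dihydroxy-3-methylphenyl)-15-hydroxy-3,7,11,15-tetramethyl-12-oxohexadeca-2,6,13-trien-5-yl acetate, via quinone 28 (not isolated)
Conditions: (NH4)2Ce(NO3)6 (2.5 equiv), MeCN/H2O (2:1), 0 °C, 20 min; then aq. Na2S2O4, Et2O, rt, Ar
Reagents that add atoms: water O
Why: Oxidative demethylation of a para‑dimethoxyarene through its radical cation gives the para‑quinone while sparing acetate, enone and olefins, and the dithionite reductive work‑up gives the hydroquinone without acid that could cyclise it onto the 2′‑olefin.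

**Compound list**
1 | 2-methylphenol (o-cresol) | Cc1ccccc1O | starting material
2 | 2-bromo-6-methylphenol | Cc1cccc(Br)c1O | intermediate
3 | 2-bromo-6-methylcyclohexa-2,5-diene-1,4-dione | CC1=CC(=O)C=C(Br)C1=O | intermediate
4 | 2-bromo-6-methylbenzene-1,4-diol | Cc1cc(O)cc(Br)c1O | intermediate
5 | 1-bromo-2,5-dimethoxy-3-methylbenzene | COc1cc(C)c(OC)c(Br)c1 | intermediate
6 | but-3-yn-1-ol | C#CCCO | starting material
7 | formaldehyde (used as paraformaldehyde) | C=O | starting material
8 | [(1E)-4-(dimethylalumanyloxy)-2-methylbut-1-en-1-yl]dimethylalumane | C[Al](C)/C=C(\C)CCO[Al](C)C | intermediate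
9 | lithium butyl[(1E)-4-(dimethylalumanyloxy)-2-methylbut-1-en-1-yl]dimethylaluminate | [Li+].CCCC[Al-](C)(C)/C=C(\C)CCO[Al](C)C | intermediate
10 | (2E)-3-methylpent-2-ene-1,5-diol | OC/C=C(\C)CCO | intermediate
11 | (3E)-5-chloro-3-methylpent-3-en-1-ol | ClC/C=C(\C)CCO | intermediate
12 | (2,5-dimethoxy-3-methylphenyl)magnesium bromide | COc1cc(C)c(OC)c([Mg]Br)c1 | intermediate
13 | (3E)-5-(2,5-dimethoxy-3-methylphenyl)-3-methylpent-3-en-1-ol | COc1cc(C)c(OC)c(C/C=C(\C)CCO)c1 | intermediate
14 | (3E)-5-(2,5-dimethoxy-3-methylphenyl)-3-methylpent-3-enal | COc1cc(C)c(OC)c(C/C=C(\C)CC=O)c1 | intermediate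
15 | pent-1-en-4-yne | C=CCC#C | starting material
16 | dimethyl[(1E)-2-methylpenta-1,4-dien-1-yl]alumane | C[Al](C)/C=C(\C)CC=C | intermediate
17 | (1E)-1-iodo-2-methylpenta-1,4-diene | I/C=C(\C)CC=C | intermediate
18 | (2E,5S,6E)-1-(2,5-dimethoxy-3-methylphenyl)-3,7-dimethyldeca-2,6,9-trien-5-ol | COc1cc(C)c(OC)c(C/C=C(\C)C[C@H](O)/C=C(\C)CC=C)c1 | intermediate
19 | 2-bromopropanoyl bromide (racemic) | CC(Br)C(Br)=O | starting material
20 | N-methylaniline | CNc1ccccc1 | starting material
21 | rac-2-bromo-N-methyl-N-phenylpropanamide | CC(Br)C(=O)N(C)c1ccccc1 | intermediate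
22 | (2S,6E,8S,10E)-12-(2,5-dimethoxy-3-methylphenyl)-8-hydroxy-N,2,6,10-tetramethyl-N-phenyldodeca-6,10-dienamide | COc1cc(C)c(OC)c(C/C=C(\C)C[C@H](O)/C=C(\C)CCC[C@H](C)C(=O)N(C)c2ccccc2)c1 | intermediate
23 | 2-methylbut-3-yn-2-ol | CC(C)(O)C#C | starting material
24 | (3E)-2-methyl-4-(tributylstannyl)but-3-en-2-ol | CCCC[Sn](CCCC)(CCCC)/C=C/C(C)(C)O | intermediate
25 | lithium (3E)-4-lithio-2-methylbut-3-en-2-olate | [Li]/C=C/C(C)(C)O[Li] | intermediate
26 | (3E,6S,10E,12S,14E)-16-(2,5-dimethoxy-3-methylphenyl)-2,12-dihydroxy-2,6,10,14-tetramethylhexadeca-3,10,14-trien-5-one | COc1cc(C)c(OC)c(C/C=C(\C)C[C@H](O)/C=C(\C)CCC[C@H](C)C(=O)/C=C/C(C)(C)O)c1 | intermediate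
27 | (2E,5S,6E,11S,13E)-1-(2,5-dimethoxy-3-methylphenyl)-15-hydroxy-3,7,11,15-tetramethyl-12-oxohexadeca-2,6,13-trien-5-yl acetate | COc1cc(C)c(OC)c(C/C=C(\C)C[C@H](OC(C)=O)/C=C(\C)CCC[C@H](C)C(=O)/C=C/C(C)(C)O)c1 | intermediate
28 | (2E,5S,6E,11S,13E)-15-hydroxy-3,7,11,15-tetramethyl-1-(5-methyl-3,6-dioxocyclohexa-1,4-dien-1-yl)-12-oxohexadeca-2,6,13-trien-5-yl acetate | CC1=CC(=O)C=C(C/C=C(\C)C[C@H](OC(C)=O)/C=C(\C)CCC[C@H](C)C(=O)/C=C/C(C)(C)O)C1=O | intermediate
29 | (2E,5S,6E,11S,13E)-1-(2,5-dihydroxy-3-methylphenyl)-15-hydroxy-3,7,11,15-tetramethyl-12-oxohexadeca-2,6,13-trien-5-yl acetate (CNP0285180.1) | CC(=O)O[C@H](/C=C(\C)CCC[C@H](C)C(=O)/C=C/C(C)(C)O)C/C(C)=C/Cc1cc(O)cc(C)c1O | target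

**Step count**
Total: 15 steps. Longest linear sequence: 10 steps (steps 1, 2, 3, 6, 7, 9, 11, 13, 14, 15).

**Three steps most likely to fail, with fallbacks**

Step 11 (nickel‑hydride hydroalkylation of the advanced triene alcohol). The free allylic hydroxyl may be silylated, the skipped diene may chain‑walk, and enantioselectivity on this substrate is untested. The fallback sets out from 15 (using 21 and 14 from the main route) and comes back at 22; it moves the radical coupling to a simple olefin and builds the chain afterwards. Pent‑1‑en‑4‑yne 15 is C‑silylated (EtMgBr, Me3SiCl) to trimethyl(pent-4-en-1-yn-1-yl)silane F3. F3 is coupled with 21 under the step 11 conditions to give (2S)-N,2-dimethyl-N-phenyl-7-(trimethylsilyl)hept-6-ynamide F4. K2CO3/MeOH then gives (2S)-N,2-dimethyl-N-phenylhept-6-ynamide F5. Methylalumination (Me3Al, Cp2ZrCl2 cat.) and iodinolysis give (2S,6E)-7-iodo-N,2,6-trimethyl-N-phenylhept-6-enamide F6, which is joined to aldehyde 14 by the asymmetric Ni/Cr coupling of step 9 to give 22.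

Step 9 (asymmetric Ni/Cr coupling). An unbranched, isomerisation‑prone β,γ‑unsaturated aldehyde may give only moderate enantioselectivity. The fallback sets out from 14 and 17 and comes back at 18; it replaces asymmetric addition by oxidation and asymmetric reduction. Ligand‑free coupling (CrCl2, NiCl2 cat., DMF) gives rac-(2E,6E)-1-(2,5-dimethoxy-3-methylphenyl)-3,7-dimethyldeca-2,6,9-trien-5-ol F1. MnO2 oxidation gives (2E,6E)-1-(2,5-dimethoxy-3-methylphenyl)-3,7-dimethyldeca-2,6,9-trien-5-one F2. Corey–Bakshi–Shibata reduction with the (R)-2-methyl oxazaborolidine and catecholborane at −78 °C (the conjugated alkenyl group acting as the large substituent) returns 18.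

Step 13 (alkenyllithium addition to the anilide). Risks are premature collapse of the tetrahedral adduct with over‑addition, and epimerisation at C11′. The fallback sets out from 22 and comes back at 26; it builds the enone by olefin cross‑metathesis instead. Vinylmagnesium bromide (THF, −78 °C, acidic inverse quench) converts 22 into (4S,8E,10S,12E)-14-(2,5-dimethoxy-3-methylphenyl)-10-hydroxy-4,8,12-trimethyltetradeca-1,8,12-trien-3-one F7. Cross‑metathesis of F7 with commercial 2‑methylbut‑3‑en‑2‑ol (second‑generation Hoveyda–Grubbs catalyst, CH2Cl2, 40 °C; the trisubstituted olefins are inert) gives the E enone 26.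

**Further compounds**
F1 | step 9 | rac-(2E,6E)-1-(2,5-dimethoxy-3-methylphenyl)-3,7-dimethyldeca-2,6,9-trien-5-ol | COc1cc(C)c(OC)c(C/C=C(\C)CC(O)/C=C(\C)CC=C)c1
F2 | step 9 | (2E,6E)-1-(2,5-dimethoxy-3-methylphenyl)-3,7-dimethyldeca-2,6,9-trien-5-one | COc1cc(C)c(OC)c(C/C=C(\C)CC(=O)/C=C(\C)CC=C)c1
F3 | step 11 | trimethyl(pent-4-en-1-yn-1-yl)silane | C=CCC#C[Si](C)(C)C
F4 | step 11 | (2S)-N,2-dimethyl-N-phenyl-7-(trimethylsilyl)hept-6-ynamide | C[C@@H](CCCC#C[Si](C)(C)C)C(=O)N(C)c1ccccc1
F5 | step 11 | (2S)-N,2-dimethyl-N-phenylhept-6-ynamide | C[C@@H](CCCC#C)C(=O)N(C)c1ccccc1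
F6 | step 11 | (2S,6E)-7-iodo-N,2,6-trimethyl-N-phenylhept-6-enamide | C[C@@H](CCC/C(C)=C/I)C(=O)N(C)c1ccccc1
F7 | step 13 | (4S,8E,10S,12E)-14-(2,5-dimethoxy-3-methylphenyl)-10-hydroxy-4,8,12-trimethyltetradeca-1,8,12-trien-3-one | COc1cc(C)c(OC)c(C/C=C(\C)C[C@H](O)/C=C(\C)CCC[C@H](C)C(=O)C=C)c1
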